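The flask was a closed, stirred vessel in which a single-handed catalyst carried two mirror-image substrates to their products. Each turnover cost one partner, which came out of a solid reagent, and the protic impurity consumed partner as well.

left-handed substrate 0.80 M; solid reagent 0.800 equiv; protic impurity 0.160 M; free catalyst 1.2 mol%; right-handed substrate 0.80 M; time 5.0 h

    partner + catalyst intermediate A → free catalyst + left-handed product (k1 = 0.45 M⁻¹ s⁻¹)
    partner + protic impurity → quenched reagent (k2 = 0.031 M⁻¹ s⁻¹)
    free catalyst + right-handed substrate ⇌ catalyst intermediate B (K3 = 0.90 M⁻¹, k3 = 4.8 M⁻¹ s⁻¹)
    solid reagent ⇌ partner, rate k4*(cs4 - [partner]) while solid is left; crystals form when [partner] > cs4 (cs4 = 0.40 M, k4 = 0.0042 s⁻¹)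
    partner + catalyst intermediate B → free catalyst + right-handed product (k5 = 0.0093 M⁻¹ s⁻¹)
    free catalyst + left-handed substrate ⇌ catalyst intermediate A (K6 = 0.51 M⁻¹, k6 = 29 M⁻¹ s⁻¹)

- free catalyst is single-handed; left-handed substrate and right-handed substrate are mirror images of each other, charged as a racemate, each of them at the stated concentration
- given per volume of solution although it is solid: solid reagent
- at the start none of the solid reagent is in solution
- the reaction counts as stopped when no species that holds the left-handed substrate and right-handed substrate together changes by six tenths of a point or more over the second half of the time
- run time (flask): 5.0 h

- which holds at 5.0 h: what has brought the reaction to rest, or that it has not come to rest (for what has run out or reacted, a solid counts together with what of it has only dissolved) (the partner has run out first / no working catalyst is left / it is still moving / forward and back rates have come level / all of the left-handed substrate has reacted)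
- how much of the left-handed substrate and right-handed substrate together has reacted by 5.0 h
- how much left-handed product there is at 5.0 h, in percent of the left-handed substrate and right-handed substrate together charged
- how much right-handed substrate there is at 5.0 h, in percent of the left-handed substrate and right-handed substrate together charged

I began with the account of partner. The reagent charge could pay for 40.0 % of left-handed product, and the impurity claimed 10.0 %, which left 30.0 %. I called this the turnover budget, the partner left for catalysis after the impurity's share, in percent of both substrates together. It was less than the half of the charge that was left-handed substrate, so I took partner as the limiting reagent. I expected the impurity to be paid early, because partner's half-life against it at its charged amount, 2.3 min, was shorter than its half-life against the left-handed turnover at the start, 13.9 min.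

To split the budget, I assumed both binding steps stayed near equilibrium. At equal concentrations the left-handed substrate then reacted faster than the right-handed one by a selectivity factor of 27.4. For this flask I therefore took the fraction of right-handed substrate remaining as the fraction of left-handed substrate remaining, raised to the power one over that factor.

| Round | Left-handed product assumed | Left-handed substrate remaining, of its charge | Right-handed product that follows |
|---|---|---|---|
| first | 30.0 % | 40.0 % | 1.64 % |
| second | 28.4 % | 43.3 % | 1.50 % |

The first row gave the left-handed product the whole budget, yet it implied 1.64 % of right-handed product, which the budget also had to pay for. The second row paid that, and its two products summed to 29.9 %, so I stopped there. With the second row's substrate, partner's half-life against the left-handed turnover was 28.7 min, and the run lasted about ten times that. I therefore committed to partner running out, with conversion near the budget, 28.4 % of left-handed product and 48.5 % of right-handed substrate.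

The forecast differed: it is still moving, 63 % converted, 50 % left-handed product and 37 % right-handed substrate. Its grounds were: “The remaining dissolved partner then slowly consumes right-handed substrate”. Those numbers are what one gets with solid reagent held at its starting value.

The flask's answer was: the partner has run out first, with 0.017 % of the charged partner remaining, solid or dissolved, at 5.00 h. It gave 30.3 % converted against my budget of 30.0 %, 28.5 % left-handed product and 48.3 % right-handed substrate. The neighbouring flask with 0.40 M of protic impurity had a budget of 15.0 %, and that flask converted 15.3 %.

Its constants come from no measurement; the rest is arithmetic.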